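**Plan**

Ring labels: A is the methyl 5‑hydroxy‑3‑methoxybenzoate ring, B the 6‑hydroxy‑4‑methylbenzoyl ring, C the 5‑methylpyrogallol ring (O1, O2, O3 on C1–C3), D the 4‑hydroxy‑2,6‑bis(methoxycarbonyl)benzoyl ring.

1. Cuts, in order: the ring B C(=O)–O1(ring C) ester; then the oxygen O2 between the ring D carbonyl carbon and ring C C2 is removed, giving a benzophenone; then the ketone–ring C bond and both ring D C–CO2Me bonds.
2. In the A–B half: the diaryl ether bond ring A O–C2(ring B), and the ring A C5–O bond.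
3. Enabling feature: O2 is the central oxygen of ring C and is bonded to C2, which lies between the oxygen‑bearing C1 and C3. The acyl group on O2 is a benzoyl flanked by two esters, so the D–C ester is a 2,6‑dihydroxyaryl/2,6‑diester benzophenone with one oxygen inserted.
4. Forward: no ring is built; all four benzene rings are bought. Order of joining: C + D (aryllithium/aldehyde, oxidation, double carbonylation), oxygen insertion, then the A–B acid (SNAr, Pinnick) is esterified onto O1 of ring C, then debenzylation.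
5. Stereochemistry: the target has no stereogenic element. The only stereocentre on the way (carbinol 8, racemic) is erased by oxidation.

Key step: step 8

Remark (assumption): the SMILES carries no stereodescriptor and the molecule is achiral, so there is nothing to control. 3,5‑Dibromophenol and 2,6‑difluoro‑4‑methylbenzaldehyde are taken as catalogue chemicals; orcinol is used anhydrous.

**Route**

Step 1
Reactants: 1 orcinol (5‑methylbenzene‑1,3‑diol)
Product: 2 1,3‑bis(methoxymethoxy)‑5‑methylbenzene
Conditions: NaH, DMF, 0 °C; MOMCl, 0 °C → rt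
Reagents that add atoms: chloromethyl methyl ether, COCCl
Why: Williamson O‑alkylation of both phenoxides; the MOM ethers later direct lithiation to the carbon between them and come off under mild acid.

Step 2
Reactants: 3 3,5‑dibromophenol
Product: 4 1‑(benzyloxy)‑3,5‑dibromobenzene
Conditions: BnBr, K2CO3, DMF, rt
Reagents that add atoms: benzyl bromide, BrCc1ccccc1
Why: Williamson benzylation of the phenoxide; the benzyl ether should survive every later step up to the final hydrogenolysis.

Step 3
Reactants: 4 1‑(benzyloxy)‑3,5‑dibromobenzene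
Product: 6 4‑(benzyloxy)‑2,6‑dibromobenzaldehyde, via [4‑(benzyloxy)‑2,6‑dibromophenyl]lithium 5 (not isolated)
Conditions: LDA, THF, −78 °C; DMF, −78 → 0 °C; aq. NH4Cl
Reagents that add atoms: N,N‑dimethylformamide, CN(C)C=O
Why: Directed deprotonation and formylation: the hydrogen between the two bromines is the most acidic, and the amide base at −78 °C removes it without Br/Li exchange or aryne formation, as in the preparation of 2,6‑dibromobenzaldehyde from 1,3‑dibromobenzene.

Step 4
Reactants: 2 1,3‑bis(methoxymethoxy)‑5‑methylbenzene; 6 4‑(benzyloxy)‑2,6‑dibromobenzaldehyde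
Product: 8 rac‑[4‑(benzyloxy)‑2,6‑dibromophenyl][2,6‑bis(methoxymethoxy)‑4‑methylphenyl]methanol, via [2,6‑bis(methoxymethoxy)‑4‑methylphenyl]lithium 7 (not isolated)
Conditions: 2, n‑BuLi, THF, 0 °C, 1 h; then 6, −78 → −20 °C; aq. NH4Cl
Reagents that add atoms: none
Why: Directed ortho‑metalation between the two MOM ethers, then 1,2‑addition of the aryllithium to the non‑enolisable aldehyde, which at −78 °C should outrun Br/Li exchange; the carbinol centre forms as a racemate and is removed in step 5.

Step 5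
Reactants: 8 rac‑[4‑(benzyloxy)‑2,6‑dibromophenyl][2,6‑bis(methoxymethoxy)‑4‑methylphenyl]methanol
Product: 9 [4‑(benzyloxy)‑2,6‑dibromophenyl][2,6‑bis(methoxymethoxy)‑4‑methylphenyl]methanone
Conditions: Dess–Martin periodinane, CH2Cl2, rt
Reagents that add atoms: none
Why: Dess–Martin oxidation of a hindered secondary benzhydrol to the diaryl ketone, compatible with MOM and benzyl ethers and aryl bromides.

Step 6
Reactants: 9 [4‑(benzyloxy)‑2,6‑dibromophenyl][2,6‑bis(methoxymethoxy)‑4‑methylphenyl]methanone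
Product: 10 dimethyl 5‑(benzyloxy)‑2‑[2,6‑bis(methoxymethoxy)‑4‑methylbenzoyl]isophthalate
Conditions: Pd(OAc)2 (10 mol %), Xantphos, CO (5 bar), Et3N, MeOH–DMF, 90 °C
Reagents that add atoms: carbon monoxide, [C-]#[O+]; methanol, CO
Why: Palladium‑catalysed alkoxycarbonylation of both aryl bromides, each activated for oxidative addition by the ortho ketone; the esters are installed only after the ketone exists, so no carbinol can lactonise onto them, and ring C has no free ortho C–H for a competing cyclisation.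

Step 7
Reactants: 10 dimethyl 5‑(benzyloxy)‑2‑[2,6‑bis(methoxymethoxy)‑4‑methylbenzoyl]isophthalate
Product: 11 dimethyl 5‑(benzyloxy)‑2‑(2,6‑dihydroxy‑4‑methylbenzoyl)isophthalate
Conditions: 3 M HCl, MeOH, 45 °C
Reagents that add atoms: none
Why: Acid‑catalysed acetal exchange removes both MOM groups as dimethoxymethane; methyl esters are degenerate in methanol, the benzyl ether is stable, and the product is a chelated benzophenone that cannot close to a xanthone.

Step 8
Reactants: 11 dimethyl 5‑(benzyloxy)‑2‑(2,6‑dihydroxy‑4‑methylbenzoyl)isophthalate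
Product: 12 dimethyl 5‑(benzyloxy)‑2‑[(2,6‑dihydroxy‑4‑methylphenoxy)carbonyl]isophthalate
Conditions: mCPBA (2 equiv), TFA (0.2 equiv), CH2Cl2, 0 °C → rt, dark
Reagents that add atoms: 3‑chloroperoxybenzoic acid, OOC(=O)c1cccc(Cl)c1
Why: The peracid adds to the ketone carbonyl, which is polarised by the O–H···O=C hydrogen bond from the coplanar dihydroxyaryl ring and by the acid co‑catalyst, to give the Criegee adduct; ring C then shifts from carbon to the proximal peroxide oxygen as 3‑chlorobenzoate leaves, which forms the ring D C(=O)–O bond and the O–C2 bond of ring C in one event. The closest known chemistry is the Baeyer–Villiger (acid Dakin‑type) oxidation of ortho‑hydroxy‑ and ortho‑alkoxyaryl ketones to catechol monoesters, here applied at its steric limit. No ring closes and no stereocentre arises. The step needs exclusive migration of the dihydroxytolyl group, which should follow from electronics: its ipso carbon has two ortho oxygen donors and a para methyl, whereas the ring D ipso carbon, although para to the benzyloxy group, sits between two electron‑withdrawing esters. Ring hydroxylation should be held back by the acyl‑deactivated resorcinol ring of 11, a limited peracid charge and low temperature. The base‑free medium should keep the new hindered aryl ester from hydrolysis and from shifting to a neighbouring phenol, and because 12 is C2‑symmetric about O2 the ring C oxygen pattern arises without any regiochemical choice.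

Step 9
Reactants: 13 2‑hydroxy‑3‑methoxybenzoic acid (3‑methoxysalicylic acid)
Product: 15 2,5‑dihydroxy‑3‑methoxybenzoic acid, via 3‑carboxy‑4‑hydroxy‑5‑methoxyphenyl sulfate 14 (not isolated)
Conditions: K2S2O8, aq. NaOH, 10–20 °C, 24 h; then HCl to pH 1, 90 °C
Reagents that add atoms: potassium peroxodisulfate, [K+].[K+].[O-]S(=O)(=O)OOS(=O)(=O)[O-]
Why: Elbs persulfate oxidation: the phenoxide attacks a peroxide oxygen through its only free activated position, the para carbon C5, and the aryl sulfate is then hydrolysed by acid.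

Step 10
Reactants: 15 2,5‑dihydroxy‑3‑methoxybenzoic acid
Product: 16 methyl 2,5‑dihydroxy‑3‑methoxybenzoate
Conditions: MeOH, H2SO4 (cat.), reflux, N2
Reagents that add atoms: methanol, CO
Why: Fischer esterification, as used for gentisic acid; the phenols are inert under these conditions.

Step 11
Reactants: 16 methyl 2,5‑dihydroxy‑3‑methoxybenzoate
Product: 17 methyl 5‑(benzyloxy)‑2‑hydroxy‑3‑methoxybenzoate
Conditions: BnBr (1.05 equiv), K2CO3, acetone, reflux, N2
Reagents that add atoms: benzyl bromide, BrCc1ccccc1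
Why: Williamson benzylation selective for the 5‑hydroxyl, because the 2‑hydroxyl is hydrogen‑bonded to the ester carbonyl and flanked on both sides, the known behaviour of methyl gentisate.

Step 12
Reactants: 18 2,6‑difluoro‑4‑methylbenzaldehyde
Product: 19 2‑(benzyloxy)‑6‑fluoro‑4‑methylbenzaldehyde
Conditions: BnOH (1.0 equiv), NaH, THF, 0 °C → rt
Reagents that add atoms: benzyl alcohol, OCc1ccccc1
Why: Nucleophilic aromatic substitution of one aldehyde‑activated ortho fluorine by sodium benzyloxide; the alkoxy group introduced deactivates the ring toward a second substitution.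

Step 13
Reactants: 17 methyl 5‑(benzyloxy)‑2‑hydroxy‑3‑methoxybenzoate; 19 2‑(benzyloxy)‑6‑fluoro‑4‑methylbenzaldehyde
Product: 20 methyl 5‑(benzyloxy)‑2‑[3‑(benzyloxy)‑2‑formyl‑5‑methylphenoxy]‑3‑methoxybenzoate
Conditions: Cs2CO3, DMSO, 90 °C
Reagents that add atoms: none
Why: SNAr diaryl ether synthesis: the caesium phenoxide of 17 displaces the remaining fluorine ortho to the aldehyde through a Meisenheimer adduct, and neither partner has an enolisable position.

Step 14
Reactants: 20 methyl 5‑(benzyloxy)‑2‑[3‑(benzyloxy)‑2‑formyl‑5‑methylphenoxy]‑3‑methoxybenzoate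
Product: 21 2‑(benzyloxy)‑6‑[4‑(benzyloxy)‑2‑methoxy‑6‑(methoxycarbonyl)phenoxy]‑4‑methylbenzoic acid (O,O'‑dibenzyl asterric acid)
Conditions: NaClO2, NaH2PO4, 2‑methyl‑2‑butene, t‑BuOH–THF–H2O, rt
Reagents that add atoms: sodium chlorite, [Na+].[O-]Cl=O
Why: Pinnick oxidation of the aryl aldehyde to the acid, with the alkene scavenging hypochlorous acid so that the electron‑rich rings are not chlorinated; methyl ester and benzyl ethers are untouched.

Step 15
Reactants: 21 O,O'‑dibenzyl asterric acid; 12 dimethyl 5‑(benzyloxy)‑2‑[(2,6‑dihydroxy‑4‑methylphenoxy)carbonyl]isophthalate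
Product: 23 tri‑O‑benzyl derivative of the target (ring C O1 acylated by the dibenzyl asterric acyl group; O2 carries the ring D acyl group; O3 free; benzyl ethers on ring A O5 / ring B O6 / ring D O4), via O,O'‑dibenzylasterroyl chloride 22 (not isolated)
Conditions: 21, (COCl)2, DMF (cat.), CH2Cl2, 0 °C → rt, concentrate; then 12 (2 equiv), pyridine, DMAP (cat.), CH2Cl2, 0 °C → rt
Reagents that add atoms: none
Why: Acid chloride formation followed by pyridine/DMAP acylation of one of the two equivalent phenols of 12 (depside‑type esterification); excess diol and the crowding created by the first acylation should limit double acylation, the weak base should leave the hindered ring D ester in place, and both ortho carbons of ring A are substituted so the acyl cation cannot close to a xanthone.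

Step 16
Reactants: 23 tri‑O‑benzyl derivative of the target
Product: 24 target
Conditions: H2 (1 atm), 10 % Pd/C, EtOAc–THF, rt
Reagents that add atoms: none
Why: Hydrogenolysis of the three benzyl aryl ethers under neutral conditions, to which the aryl esters, methyl esters and the diaryl ether are inert.

**Compound list**

1 | orcinol (5‑methylbenzene‑1,3‑diol) | Cc1cc(O)cc(O)c1 | starting material
2 | 1,3‑bis(methoxymethoxy)‑5‑methylbenzene | Cc1cc(OCOC)cc(OCOC)c1 | intermediate
3 | 3,5‑dibromophenol | Oc1cc(Br)cc(Br)c1 | starting material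
4 | 1‑(benzyloxy)‑3,5‑dibromobenzene | Brc1cc(Br)cc(OCc2ccccc2)c1 | intermediate
5 | [4‑(benzyloxy)‑2,6‑dibromophenyl]lithium | [Li]c1c(Br)cc(OCc2ccccc2)cc1Br | intermediate
6 | 4‑(benzyloxy)‑2,6‑dibromobenzaldehyde | O=Cc1c(Br)cc(OCc2ccccc2)cc1Br | intermediate
7 | [2,6‑bis(methoxymethoxy)‑4‑methylphenyl]lithium | [Li]c1c(OCOC)cc(C)cc1OCOC | intermediate
8 | rac‑[4‑(benzyloxy)‑2,6‑dibromophenyl][2,6‑bis(methoxymethoxy)‑4‑methylphenyl]methanol | OC(c1c(Br)cc(OCc2ccccc2)cc1Br)c1c(OCOC)cc(C)cc1OCOC | intermediate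
9 | [4‑(benzyloxy)‑2,6‑dibromophenyl][2,6‑bis(methoxymethoxy)‑4‑methylphenyl]methanone | O=C(c1c(Br)cc(OCc2ccccc2)cc1Br)c1c(OCOC)cc(C)cc1OCOC | intermediate
10 | dimethyl 5‑(benzyloxy)‑2‑[2,6‑bis(methoxymethoxy)‑4‑methylbenzoyl]isophthalate | COC(=O)c1cc(OCc2ccccc2)cc(C(=O)OC)c1C(=O)c1c(OCOC)cc(C)cc1OCOC | intermediate
11 | dimethyl 5‑(benzyloxy)‑2‑(2,6‑dihydroxy‑4‑methylbenzoyl)isophthalate | COC(=O)c1cc(OCc2ccccc2)cc(C(=O)OC)c1C(=O)c1c(O)cc(C)cc1O | intermediate
12 | dimethyl 5‑(benzyloxy)‑2‑[(2,6‑dihydroxy‑4‑methylphenoxy)carbonyl]isophthalate | Cc1cc(O)c(OC(=O)c2c(C(=O)OC)cc(OCc3ccccc3)cc2C(=O)OC)c(O)c1 | intermediate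
13 | 2‑hydroxy‑3‑methoxybenzoic acid | COc1cccc(C(=O)O)c1O | starting material
14 | 3‑carboxy‑4‑hydroxy‑5‑methoxyphenyl sulfate (present as its salt; drawn as the hydrogen sulfate) | COc1cc(OS(=O)(=O)O)cc(C(=O)O)c1O | intermediate
15 | 2,5‑dihydroxy‑3‑methoxybenzoic acid | COc1cc(O)cc(C(=O)O)c1O | intermediate
16 | methyl 2,5‑dihydroxy‑3‑methoxybenzoate | COC(=O)c1cc(O)cc(OC)c1O | intermediate
17 | methyl 5‑(benzyloxy)‑2‑hydroxy‑3‑methoxybenzoate | COC(=O)c1cc(OCc2ccccc2)cc(OC)c1O | intermediate
18 | 2,6‑difluoro‑4‑methylbenzaldehyde | Cc1cc(F)c(C=O)c(F)c1 | starting material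
19 | 2‑(benzyloxy)‑6‑fluoro‑4‑methylbenzaldehyde | Cc1cc(F)c(C=O)c(OCc2ccccc2)c1 | intermediate
20 | methyl 5‑(benzyloxy)‑2‑[3‑(benzyloxy)‑2‑formyl‑5‑methylphenoxy]‑3‑methoxybenzoate | COC(=O)c1cc(OCc2ccccc2)cc(OC)c1Oc1cc(C)cc(OCc2ccccc2)c1C=O | intermediate
21 | 2‑(benzyloxy)‑6‑[4‑(benzyloxy)‑2‑methoxy‑6‑(methoxycarbonyl)phenoxy]‑4‑methylbenzoic acid | COC(=O)c1cc(OCc2ccccc2)cc(OC)c1Oc1cc(C)cc(OCc2ccccc2)c1C(=O)O | intermediate
22 | 2‑(benzyloxy)‑6‑[4‑(benzyloxy)‑2‑methoxy‑6‑(methoxycarbonyl)phenoxy]‑4‑methylbenzoyl chloride | COC(=O)c1cc(OCc2ccccc2)cc(OC)c1Oc1cc(C)cc(OCc2ccccc2)c1C(=O)Cl | intermediate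
23 | tri‑O‑benzyl derivative of the target | COC(=O)c1cc(OCc2ccccc2)cc(OC)c1Oc1cc(C)cc(OCc2ccccc2)c1C(=O)Oc1cc(C)cc(O)c1OC(=O)c1c(C(=O)OC)cc(OCc2ccccc2)cc1C(=O)OC | intermediate
24 | target | COC(=O)c1cc(O)cc(OC)c1Oc1cc(C)cc(O)c1C(=O)Oc1cc(C)cc(O)c1OC(=O)c1c(C(=O)OC)cc(O)cc1C(=O)OC | target

**Totals**

Total step count: 16.
Longest linear sequence: 9 steps (3 → 4 → 6 → 8 → 9 → 10 → 11 → 12 → 23 → 24; steps 2–8, 15, 16).

**Steps most likely to fail**

Step 8. The peracid may add too slowly to a carbonyl that is screened on both faces by the ester groups of the perpendicular ring D and damped by the chelating phenols. Peracid hydroxylation of the electron‑rich ring, or capture of the Criegee hydroxyl by a flanking ester, could then overtake the aryl shift. The fallback replaces oxygen insertion by conventional acylation; it sets out from 2 and 6 and returns at 12. Aryllithium 7, made from 2 as in step 4, is quenched with trimethyl borate to dimethyl [2,6‑bis(methoxymethoxy)‑4‑methylphenyl]boronate F1, which alkaline hydrogen peroxide oxidises in the same flask to 2,6‑bis(methoxymethoxy)‑4‑methylphenol F2. Aldehyde 6 is doubly methoxycarbonylated (Pd(OAc)2/Xantphos, CO, MeOH, Et3N) to dimethyl 5‑(benzyloxy)‑2‑formylisophthalate F3. Pinnick oxidation gives 4‑(benzyloxy)‑2,6‑bis(methoxycarbonyl)benzoic acid F4, and oxalyl chloride converts it into 4‑(benzyloxy)‑2,6‑bis(methoxycarbonyl)benzoyl chloride F5. The sodium phenoxide of F2 (NaH, THF) is acylated by F5 to dimethyl 5‑(benzyloxy)‑2‑{[2,6‑bis(methoxymethoxy)‑4‑methylphenoxy]carbonyl}isophthalate F6. HCl in methanol at room temperature then removes the MOM groups and should deliver 12.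

Step 6. The second carbonylation may stall at a C–Br bond flanked by the ketone and the first ester, with protodebromination taking over. The fallback builds the carboxyl carbons by cross‑coupling and oxidative cleavage; it sets out from 9 and returns at 10. Double Suzuki–Miyaura coupling of 9 with potassium vinyltrifluoroborate (PdCl2(dppf), Cs2CO3, THF–H2O) should give [4‑(benzyloxy)‑2,6‑divinylphenyl][2,6‑bis(methoxymethoxy)‑4‑methylphenyl]methanone F7. Lemieux–Johnson cleavage (OsO4 cat., NaIO4, 2,6‑lutidine) gives 5‑(benzyloxy)‑2‑[2,6‑bis(methoxymethoxy)‑4‑methylbenzoyl]isophthalaldehyde F8. Pinnick oxidation gives 5‑(benzyloxy)‑2‑[2,6‑bis(methoxymethoxy)‑4‑methylbenzoyl]isophthalic acid F9, and carboxylate alkylation (MeI, K2CO3, DMF) leads to 10.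

Step 15. Acyl transfer between a di‑ortho‑substituted aroyl chloride and a hindered, hydrogen‑bonded phenol may be slow. This would give time for a base‑induced shift of the ring D acyl group from O2 to O1 and for double acylation. The fallback inverts the order of esterification and oxygen insertion; it sets out from 11 and 22 and returns at 23. One of the two equivalent phenols of ketone 11, which has no neighbouring ester that could migrate, is acylated with 22 (pyridine, DMAP) to dimethyl 5‑(benzyloxy)‑2‑[2‑({2‑(benzyloxy)‑6‑[4‑(benzyloxy)‑2‑methoxy‑6‑(methoxycarbonyl)phenoxy]‑4‑methylbenzoyl}oxy)‑6‑hydroxy‑4‑methylbenzoyl]isophthalate F10. The peracid oxidation of step 8 is then run on F10; the remaining free ortho phenol still activates the ketone and the oxygenated ring should migrate, giving 23 directly.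

**Further compounds**

F1 | step 8 | dimethyl [2,6‑bis(methoxymethoxy)‑4‑methylphenyl]boronate | COB(OC)c1c(OCOC)cc(C)cc1OCOC
F2 | step 8 | 2,6‑bis(methoxymethoxy)‑4‑methylphenol | Cc1cc(OCOC)c(O)c(OCOC)c1
F3 | step 8 | dimethyl 5‑(benzyloxy)‑2‑formylisophthalate | COC(=O)c1cc(OCc2ccccc2)cc(C(=O)OC)c1C=O
F4 | step 8 | 4‑(benzyloxy)‑2,6‑bis(methoxycarbonyl)benzoic acid | COC(=O)c1cc(OCc2ccccc2)cc(C(=O)OC)c1C(=O)O
F5 | step 8 | 4‑(benzyloxy)‑2,6‑bis(methoxycarbonyl)benzoyl chloride | COC(=O)c1cc(OCc2ccccc2)cc(C(=O)OC)c1C(=O)Cl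
F6 | step 8 | dimethyl 5‑(benzyloxy)‑2‑{[2,6‑bis(methoxymethoxy)‑4‑methylphenoxy]carbonyl}isophthalate | COC(=O)c1cc(OCc2ccccc2)cc(C(=O)OC)c1C(=O)Oc1c(OCOC)cc(C)cc1OCOC
F7 | step 6 | [4‑(benzyloxy)‑2,6‑divinylphenyl][2,6‑bis(methoxymethoxy)‑4‑methylphenyl]methanone | C=Cc1cc(OCc2ccccc2)cc(C=C)c1C(=O)c1c(OCOC)cc(C)cc1OCOC
F8 | step 6 | 5‑(benzyloxy)‑2‑[2,6‑bis(methoxymethoxy)‑4‑methylbenzoyl]isophthalaldehyde | O=Cc1cc(OCc2ccccc2)cc(C=O)c1C(=O)c1c(OCOC)cc(C)cc1OCOC
F9 | step 6 | 5‑(benzyloxy)‑2‑[2,6‑bis(methoxymethoxy)‑4‑methylbenzoyl]isophthalic acid | OC(=O)c1cc(OCc2ccccc2)cc(C(=O)O)c1C(=O)c1c(OCOC)cc(C)cc1OCOC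
F10 | step 15 | dimethyl 5‑(benzyloxy)‑2‑[2‑({2‑(benzyloxy)‑6‑[4‑(benzyloxy)‑2‑methoxy‑6‑(methoxycarbonyl)phenoxy]‑4‑methylbenzoyl}oxy)‑6‑hydroxy‑4‑methylbenzoyl]isophthalate | COC(=O)c1cc(OCc2ccccc2)cc(OC)c1Oc1cc(C)cc(OCc2ccccc2)c1C(=O)Oc1cc(C)cc(O)c1C(=O)c1c(C(=O)OC)cc(OCc2ccccc2)cc1C(=O)OC
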